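## The problem

7-O-Methyltetrahydroochnaflavone is a biflavanone: two 2-arylchroman-4-one units joined by a diaryl ether from C3' of ring B of unit 1 to C4' of ring B of unit 2. Each unit has one stereocentre, C2, and both are S. They lie nine bonds apart across a freely rotating ether, so neither can direct the other and each must be set by a reagent or catalyst. Both centres are benzylic ethers β to a ketone. Deprotonation at C3 opens ring C to a 2'-hydroxychalcone that recloses without selectivity, so base and long heating must be avoided once a flavanone (or the dihydropyranone that precedes it) exists, and strong acid is unwelcome at the para-oxygenated benzylic carbon. Four phenols need protection that can be removed under neutral conditions. The two rings A differ by a single methyl group (5-OH/7-OMe in unit 1, 5,7-dihydroxy in unit 2), a difference that a phloroglucinol-based route can secure only by selective protection. The feature that opens another way is ring A of unit 1 itself: a benzene fused at C4a–C8a whose other carbons carry OH (C5), H (C6), OMe (C7) and H (C8). This is the resorcinol monomethyl ether pattern that arises when a vinylketene built on the C8a=C4a bond takes up methoxyacetylene.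

## Retrosynthesis

**26 to 25.** The last operation should only uncover phenols. Cutting the three O–benzyl bonds of target 26 leads to tribenzyl ether 25. Hydrogenolysis is neutral and leaves both C2 centres alone. Methyl ethers would need a Lewis acid that cannot spare the 7-OMe group, and silyl ethers would need fluoride, which is basic enough to open ring C. The 5-OH of unit 1 stays free throughout because it is chelated to the C4 carbonyl. The forward step must not cleave the benzylic C2–O1 bonds.

**25 to 20 and 24.** The bond between C2 of unit 2 and C1' of its ring B is cut, giving arylboronic acid 20 and the achiral chromone 24. The forward reaction is a catalyst-controlled conjugate addition that runs without base, so the finished stereocentre of unit 1 is not endangered and the new one is set by the ligand alone. Forming the diaryl ether last would bring two base-labile flavanones into a copper-mediated, amine-buffered coupling. A chalcone route to unit 2 would need hydroxide. The cut gives two fragments of similar size.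

**20 to 19 to 18.** The boron is traced back through pinacol boronate 19 to aryl bromide 18. The bromine comes in with a commercial building block and is inert to copper, titanium, tin, diazomethane and long-wavelength light, so it can be carried as a spectator until it is needed.

**18 to 10 and 13 (key disconnection).** Three bonds of ring A are cut: C5–C6, C7–C8 and C4a–C5. The whole ring is removed, leaving dihydropyranone diazoketone 10 and methoxyacetylene 13. The usual cuts at O1–C2 (chalcone closure) or C2–C1' (addition to a 5-hydroxy-7-methoxychromone) both start from a phloroglucinol whose oxygens must be told apart. Here the 5-OH/7-OMe pattern follows from the polarity of the ynol ether. The precursor is monocyclic with one stereocentre that does not take part. The forward step must excite the diazoketone selectively in the presence of an enone and must run without acid or base.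

**10 to 8 to 7.** The diazoacetyl group is cut between the acyl carbon and the diazo carbon, leading through acid chloride 9 to acid 8 and its methyl ester 7. The dihydropyranone opens by E1cB elimination once C3 is deprotonated, so both transformations have to be non-basic.

**7 to 3 and 5.** The pyranone is cut at C2–C3 and O1–C6, the hetero-Diels–Alder retron, giving aldehyde 3 and bis(silyloxy)diene 5. This single step forms ring C, sets C2 and brings in the carboxyl carbon at C6. A stepwise aldol, oxalate Claisen condensation and cyclodehydration reach the same ester in more steps and are held as a fallback. Diene 5 is one step from methyl acetopyruvate 4.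

**3 to 1 and 2; reagents.** The diaryl ether C–O bond of 3 is cut to phenol 1 and boronic acid 2. Oxidative copper coupling at room temperature keeps the bromine, which a hot Ullmann coupling would not, and the ring has no activating group for SNAr. Methoxyacetylene 13 is made fresh from chloroacetal 11. Chromone 24 comes from phloroacetophenone 21 through dibenzyl ether 22 and enaminone 23.

## Roads not taken

**Alternative 1: both rings C closed by SNAr.**
- Cut: both O1–C8a bonds, leading to the bis(β-hydroxy ketone) A1 with a fluorine ortho to each aryl ketone.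
- Forward step: Cs2CO3 in DMF lets each (S)-carbinol oxygen displace its fluoride and gives tetrabenzyl ether A2 in one operation.
- Merits: both heterocycles form together, the stereocentres are set earlier at the carbinol stage and are not bonding partners in the closure, and no light or diazo compound is needed. In convergence this road is better than the chosen one.
- Weak points: the fluoroarenes carry two alkoxy donors and are activated only by the ortho acyl group, so the displacement needs heat. Under carbonate in hot DMF a β-hydroxy ketone undergoes retro-aldol cleavage and dehydration to the chalcone, and the flavanones formed can reopen and epimerise. The two fluorinated ring-A ketones must be differentially protected, so the methyl/benzyl distinction is made by protecting-group work.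
- Comparison: the chosen plan closes ring A under neutral conditions where C2 is not at risk, and it takes the 5-OH/7-OMe pattern from regiochemistry.

**Alternative 2: ring B of unit 2 by cobalt-catalysed cycloaddition.**
- Cut: the C1'–C6' and C2'–C3' bonds of the para-phenylene ring, giving ethynylchromanone A3 and aryloxydiene A4.
- Forward step: CoBr2(dppe) with Zn and ZnI2 joins them, and DDQ in the same flask dehydrogenates the cycloadduct to chloride A5.
- Merits: the arene and the diaryl ether pattern arise in a neutral, para-selective step, without copper, and the step is thermal. That is an advantage over a photochemical key step.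
- Weak points: A4 is an acid-sensitive 2-aryloxydiene of unproven behaviour in this catalysis. The stereocentre of A3 is propargylic and β to a ketone, so it can eliminate. DDQ meets benzyl ethers and electron-rich rings. Above all, unit 1 is left to be built afterwards from an aryl chloride, with its ring A pattern still unsolved.
- Comparison: this road spends its key step on the ring that poses no selectivity problem. The chosen plan buys that ring as boronic acid 2 and spends its key step on the differentiated ring A.

**Alternative 3: ring C of unit 1 by aryne annulation.**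
- Cut: O1–C8a and C4–C4a, giving β-hydroxy Weinreb amide A6 and silyl triflate A7.
- Forward step: the sodium alkoxide of A6 adds to the aryne released from A7 by CsF, and the aryl anion is acylated by the amide to give 5-O-benzyl flavanone A8.
- Merits: ring A arrives as one piece and ring C closes in the same step. The 3-alkoxy group of the aryne directs the alkoxide to the distal carbon and places the anion where acylation is needed. No light or diazomethane is involved, and the step count to the bromide stage is comparable or lower.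
- Weak points: the alkoxide of a β-hydroxy amide with a para-oxygenated aryl group can undergo retro-aldol cleavage and elimination. The aryl anion must be acylated faster than it is protonated. A7 is a fourfold differentiated phloroglucinol that takes several selective steps, and the 5-oxygen ends benzylated.
- Comparison: the chosen plan keeps strong base away from the stereocentre, needs no differentiated arene and gives the free 5-OH directly.

Key step: step 7

Assumption: the sense of induction of the two chiral catalysts is assigned by analogy with simpler substrates ((S)-BINOL/Ti(OiPr)4 attacking the Si face of an aryl aldehyde; (R)-t-BuPyOx/Pd(OCOCF3)2 giving the 2S chromanone); if either analogy fails, the antipodal ligand, equally available, is used.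

## Route

Step 1
Reactants: 1 4-(benzyloxy)-3-hydroxybenzaldehyde; 2 4-bromophenylboronic acid
Product: 3 4-(benzyloxy)-3-(4-bromophenoxy)benzaldehyde
Conditions: Cu(OAc)2 (1 equiv), pyridine (5 equiv), 4 Å MS, CH2Cl2, air, rt
Reagents that add atoms: none
Why: Chan–Lam O-arylation: the aryl group passes from boron to the copper phenoxide and the C–O bond forms by reductive elimination from trivalent copper, with air returning copper to the divalent state; the aryl bromide and the aldehyde are inert at room temperature.

Step 2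
Reactants: 4 methyl 2,4-dioxopentanoate
Product: 5 methyl (2Z)-2,4-bis(trimethylsilyloxy)penta-2,4-dienoate
Conditions: TMSOTf (2.2 equiv), Et3N (2.5 equiv), Et2O, 0 °C
Reagents that add atoms: trimethylsilyl trifluoromethanesulfonate, C[Si](C)(C)OS(=O)(=O)C(F)(F)F
Why: Soft enolisation and O-silylation of both carbonyls of the 1,3-dicarbonyl unit, the standard route to 1,3-bis(silyloxy)dienes; the chelated enol at C2 should fix the Z geometry.

Step 3
Reactants: 3 4-(benzyloxy)-3-(4-bromophenoxy)benzaldehyde; 5 methyl (2Z)-2,4-bis(trimethylsilyloxy)penta-2,4-dienoate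
Product: 7 methyl (S)-2-[4-(benzyloxy)-3-(4-bromophenoxy)phenyl]-4-oxo-3,4-dihydro-2H-pyran-6-carboxylate, via bis-silylated aldol adduct 6 (not isolated)
Conditions: Ti(OiPr)4 (10 mol %), (S)-BINOL (20 mol %), 4 Å MS, Et2O, −20 °C; then CF3CO2H, CH2Cl2, 0 °C
Reagents that add atoms: none
Why: Enantioselective formal hetero-Diels–Alder reaction (Mukaiyama aldol addition, then acid cyclocondensation): the terminal silyl enol ether carbon of 5 should attack the Si face of the aldehyde held by the chiral titanium–BINOL complex, setting C2 as S, and CF3CO2H then removes both silyl groups and closes the ring by hemiketalisation and dehydration, as in chromone-2-carboxylate synthesis.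

Step 4
Reactants: 7 methyl (S)-2-[4-(benzyloxy)-3-(4-bromophenoxy)phenyl]-4-oxo-3,4-dihydro-2H-pyran-6-carboxylate
Product: 8 (S)-2-[4-(benzyloxy)-3-(4-bromophenoxy)phenyl]-4-oxo-3,4-dihydro-2H-pyran-6-carboxylic acid
Conditions: Me3SnOH (3 equiv), ClCH2CH2Cl, 70 °C; then 0.5 M HCl wash
Reagents that add atoms: trimethyltin hydroxide, C[Sn](C)(C)O
Why: Trimethyltin hydroxide cleaves the activated methyl ester by near-neutral hydroxide transfer, so C3 should not be enolised and the E1cB ring opening that would racemise C2 is avoided.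

Step 5
Reactants: 8 (S)-2-[4-(benzyloxy)-3-(4-bromophenoxy)phenyl]-4-oxo-3,4-dihydro-2H-pyran-6-carboxylic acid
Product: 10 (S)-2-[4-(benzyloxy)-3-(4-bromophenoxy)phenyl]-6-(2-diazoacetyl)-2,3-dihydro-4H-pyran-4-one, via acid chloride 9 (not isolated)
Conditions: (COCl)2, DMF (cat.), CH2Cl2, 0 °C to rt; then CH2N2 (3 equiv), Et2O, −10 °C
Reagents that add atoms: diazomethane, C=[N+]=[N-]; oxalyl chloride, ClC(=O)C(Cl)=O (chlorine of 9 only)
Why: Acid chloride formation followed by C-acylation of diazomethane (first stage of the Arndt–Eistert sequence), as known for chromone- and pyranone-2-carbonyl chlorides; the second equivalent of diazomethane takes up HCl, and low temperature with slow addition of 9 should disfavour dipolar cycloaddition to the C5=C6 bond.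

Step 6
Reactants: 11 2-chloro-1,1-dimethoxyethane
Product: 13 methoxyacetylene, via sodium methoxyacetylide 12 (not isolated)
Conditions: NaNH2 (3 equiv), NH3 (l), −33 °C; then sat. aq NaCl, −20 °C, distilled into cold ClCH2CH2Cl
Reagents that add atoms: sodium amide, [Na+].[NH2-] (sodium of 12 only)
Why: Classical alkoxyacetylene synthesis: amide eliminates methanol and then HCl from the chloroacetal and holds the alkyne as its sodium salt until the cold aqueous quench; the product (bp about 23 °C) is used as a fresh solution.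

Step 7
Reactants: 10 (S)-2-[4-(benzyloxy)-3-(4-bromophenoxy)phenyl]-6-(2-diazoacetyl)-2,3-dihydro-4H-pyran-4-one; 13 methoxyacetylene
Product: 18 (S)-2-[4-(benzyloxy)-3-(4-bromophenoxy)phenyl]-5-hydroxy-7-methoxychroman-4-one, via vinylketene 14 (not isolated), via cyclobutenone 15 (not isolated), via dienylketene 16 (not isolated), via cyclohexadienone 17 (not isolated)
Conditions: 13 (4 equiv), hν (365 nm), ClCH2CH2Cl, 15 °C, sealed tube; then 80 °C
Reagents that add atoms: none
Why: Excitation of the diazo n→π* band expels nitrogen and the alkenyl group migrates (photochemical Wolff rearrangement) to give vinylketene 14, whose C=C is the C8a=C4a bond of the pyranone. The electrophilic ketene carbon (future C5) bonds to the unsubstituted, nucleophilic carbon of 13 (C6) and the ketene α-carbon (C8) to the methoxy-bearing carbon (C7) in a [2+2] cycloaddition that gives cyclobutenone 15. On warming, 15 opens by four-electron electrocyclic ring opening to dienylketene 16, and ring A closes by six-electron electrocyclisation of the ketene carbon onto C4a to give 17, which tautomerises to the phenol. The closest known reaction is the Danheiser benzannulation of α,β-unsaturated α'-diazo ketones with alkoxyacetylenes to resorcinol monoethers. No stereocentre is created, since the sp3 carbons of 15 and 17 disappear on aromatisation, and C2 is not a reacting centre in this neutral medium. The step needs regioselectivity in the [2+2] addition, which the polarity of the ynol ether supplies and which places OH at C5 and OMe at C7, and it needs selective excitation, which the long wavelength should provide by addressing the diazoketone and not the enone π→π* band. The ring holds the ketene chain trans to the C4 carbonyl across C8a=C4a, so oxa-electrocyclisation to an α-pyrone is excluded. The new 5-OH is chelated to the C4 carbonyl, which should protect it from acylation by further ketene.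

Step 8
Reactants: 18 (S)-2-[4-(benzyloxy)-3-(4-bromophenoxy)phenyl]-5-hydroxy-7-methoxychroman-4-one
Product: 19 (S)-2-{4-(benzyloxy)-3-[4-(4,4,5,5-tetramethyl-1,3,2-dioxaborolan-2-yl)phenoxy]phenyl}-5-hydroxy-7-methoxychroman-4-one
Conditions: B2pin2, PdCl2(dppf) (5 mol %), KOAc, 1,4-dioxane, 80 °C
Reagents that add atoms: bis(pinacolato)diboron, CC1(C)OB(OC1(C)C)B1OC(C)(C)C(C)(C)O1
Why: Miyaura borylation: zerovalent palladium inserts into the C–Br bond, acetate mediates transmetalation from the diboron and reductive elimination gives the boronate; the weak, poorly soluble base in an aprotic solvent is chosen so that C3 is not enolised, and the chelated phenol and the ketone are tolerated.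

Step 9
Reactants: 19 (S)-2-{4-(benzyloxy)-3-[4-(4,4,5,5-tetramethyl-1,3,2-dioxaborolan-2-yl)phenoxy]phenyl}-5-hydroxy-7-methoxychroman-4-one
Product: 20 (4-{2-(benzyloxy)-5-[(S)-5-hydroxy-7-methoxy-4-oxochroman-2-yl]phenoxy}phenyl)boronic acid
Conditions: NaIO4, NH4OAc, acetone–H2O, rt
Reagents that add atoms: water, O
Why: Periodate cleaves the pinacol released in the hydrolysis equilibrium and so drives the boronate to the boronic acid at room temperature and near-neutral pH; the meta-oxygenated, chelated phenol is not a substrate for periodate.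

Step 10
Reactants: 21 2',4',6'-trihydroxyacetophenone
Product: 22 1-[2,4-bis(benzyloxy)-6-hydroxyphenyl]ethan-1-one
Conditions: BnBr (2.1 equiv), K2CO3, DMF, rt
Reagents that add atoms: benzyl bromide, BrCc1ccccc1
Why: Williamson etherification: the para hydroxyl and one ortho hydroxyl are alkylated, while the remaining ortho hydroxyl is chelated to the acetyl group and stays free under carbonate.

Step 11
Reactants: 22 1-[2,4-bis(benzyloxy)-6-hydroxyphenyl]ethan-1-one
Product: 24 5,7-bis(benzyloxy)-4H-chromen-4-one, via enaminone 23 (not isolated)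
Conditions: Me2NCH(OMe)2, toluene, 100 °C; then aq HCl, CH2Cl2, rt
Reagents that add atoms: N,N-dimethylformamide dimethyl acetal, COC(OC)N(C)C
Why: Condensation of the methyl ketone with the amide acetal gives the enaminone, and acid then promotes addition of the phenol and loss of dimethylamine, the standard route to 3-unsubstituted chromones.

Step 12
Reactants: 20 (4-{2-(benzyloxy)-5-[(S)-5-hydroxy-7-methoxy-4-oxochroman-2-yl]phenoxy}phenyl)boronic acid; 24 5,7-bis(benzyloxy)-4H-chromen-4-one
Product: 25 (S)-2-{4-(benzyloxy)-3-[4-((S)-5,7-bis(benzyloxy)-4-oxochroman-2-yl)phenoxy]phenyl}-5-hydroxy-7-methoxychroman-4-one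
Conditions: Pd(OCOCF3)2 (5 mol %), (R)-t-BuPyOx (6 mol %), NH4PF6 (30 mol %), H2O (5 equiv), ClCH2CH2Cl, 60 °C
Reagents that add atoms: none
Why: Asymmetric conjugate addition of an arylboronic acid to a chromone under divalent palladium and a chiral pyridine–oxazoline: transmetalation gives a cationic arylpalladium species, the chromone C2=C3 bond inserts with the face chosen by the ligand to set C2 of unit 2 as S, and water protonates the palladium enolate; no base is present, so neither ring C should open, and the existing stereocentre is too remote to interfere.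

Step 13
Reactants: 25 (S)-2-{4-(benzyloxy)-3-[4-((S)-5,7-bis(benzyloxy)-4-oxochroman-2-yl)phenoxy]phenyl}-5-hydroxy-7-methoxychroman-4-one
Product: 26 7-O-methyltetrahydroochnaflavone, (S)-2-{3-[4-((S)-5,7-dihydroxy-4-oxochroman-2-yl)phenoxy]-4-hydroxyphenyl}-5-hydroxy-7-methoxychroman-4-one
Conditions: H2 (1 atm), Pd/C (10%), EtOAc–MeOH, rt
Reagents that add atoms: none
Why: Hydrogenolysis of the three benzyl aryl ethers under neutral conditions; at atmospheric pressure and room temperature the aryl ketones and the C2–O1 bonds of the flavanones should survive, as in debenzylations of protected flavanones.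

## Compound list

1 | 4-(benzyloxy)-3-hydroxybenzaldehyde | O=Cc1ccc(OCc2ccccc2)c(O)c1 | starting material
2 | 4-bromophenylboronic acid | OB(O)c1ccc(Br)cc1 | starting material
3 | 4-(benzyloxy)-3-(4-bromophenoxy)benzaldehyde | O=Cc1ccc(OCc2ccccc2)c(Oc2ccc(Br)cc2)c1 | intermediate
4 | methyl 2,4-dioxopentanoate | COC(=O)C(=O)CC(C)=O | starting material
5 | methyl (2Z)-2,4-bis(trimethylsilyloxy)penta-2,4-dienoate | C=C(O[Si](C)(C)C)/C=C(O[Si](C)(C)C)/C(=O)OC | intermediate
6 | methyl (2Z,6S)-6-[4-(benzyloxy)-3-(4-bromophenoxy)phenyl]-4-oxo-2,6-bis(trimethylsilyloxy)hex-2-enoate | COC(=O)/C(O[Si](C)(C)C)=C/C(=O)C[C@H](O[Si](C)(C)C)c1ccc(OCc2ccccc2)c(Oc2ccc(Br)cc2)c1 | intermediate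
7 | methyl (S)-2-[4-(benzyloxy)-3-(4-bromophenoxy)phenyl]-4-oxo-3,4-dihydro-2H-pyran-6-carboxylate | COC(=O)C1=CC(=O)C[C@@H](c2ccc(OCc3ccccc3)c(Oc3ccc(Br)cc3)c2)O1 | intermediate
8 | (S)-2-[4-(benzyloxy)-3-(4-bromophenoxy)phenyl]-4-oxo-3,4-dihydro-2H-pyran-6-carboxylic acid | OC(=O)C1=CC(=O)C[C@@H](c2ccc(OCc3ccccc3)c(Oc3ccc(Br)cc3)c2)O1 | intermediate
9 | (S)-2-[4-(benzyloxy)-3-(4-bromophenoxy)phenyl]-4-oxo-3,4-dihydro-2H-pyran-6-carbonyl chloride | ClC(=O)C1=CC(=O)C[C@@H](c2ccc(OCc3ccccc3)c(Oc3ccc(Br)cc3)c2)O1 | intermediate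
10 | (S)-2-[4-(benzyloxy)-3-(4-bromophenoxy)phenyl]-6-(2-diazoacetyl)-2,3-dihydro-4H-pyran-4-one | [N-]=[N+]=CC(=O)C1=CC(=O)C[C@@H](c2ccc(OCc3ccccc3)c(Oc3ccc(Br)cc3)c2)O1 | intermediate
11 | 2-chloro-1,1-dimethoxyethane (chloroacetaldehyde dimethyl acetal) | COC(CCl)OC | starting material
12 | sodium methoxyacetylide | [Na+].[C-]#COC | intermediate
13 | methoxyacetylene | COC#C | intermediate
14 | (S)-2-[4-(benzyloxy)-3-(4-bromophenoxy)phenyl]-6-(2-oxoethenyl)-2,3-dihydro-4H-pyran-4-one (vinylketene) | O=C=CC1=CC(=O)C[C@@H](c2ccc(OCc3ccccc3)c(Oc3ccc(Br)cc3)c2)O1 | intermediate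
15 | (2S)-2-[4-(benzyloxy)-3-(4-bromophenoxy)phenyl]-6-(2-methoxy-4-oxocyclobut-2-en-1-yl)-2,3-dihydro-4H-pyran-4-one (both epimers at the cyclobutenone carbon) | COC1=CC(=O)C1C1=CC(=O)C[C@@H](c2ccc(OCc3ccccc3)c(Oc3ccc(Br)cc3)c2)O1 | intermediate
16 | (S)-2-[4-(benzyloxy)-3-(4-bromophenoxy)phenyl]-6-[(1E)-2-methoxy-4-oxobuta-1,3-dien-1-yl]-2,3-dihydro-4H-pyran-4-one (dienylketene) | O=C=C/C(OC)=C\C1=CC(=O)C[C@@H](c2ccc(OCc3ccccc3)c(Oc3ccc(Br)cc3)c2)O1 | intermediate
17 | (2S)-2-[4-(benzyloxy)-3-(4-bromophenoxy)phenyl]-7-methoxy-2,3-dihydro-4H-chromene-4,5(4aH)-dione (both epimers at C4a) | COC1=CC(=O)C2C(=O)C[C@@H](c3ccc(OCc4ccccc4)c(Oc4ccc(Br)cc4)c3)OC2=C1 | intermediate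
18 | (S)-2-[4-(benzyloxy)-3-(4-bromophenoxy)phenyl]-5-hydroxy-7-methoxychroman-4-one | COc1cc(O)c2c(c1)O[C@H](c1ccc(OCc3ccccc3)c(Oc3ccc(Br)cc3)c1)CC2=O | intermediate
19 | (S)-2-{4-(benzyloxy)-3-[4-(4,4,5,5-tetramethyl-1,3,2-dioxaborolan-2-yl)phenoxy]phenyl}-5-hydroxy-7-methoxychroman-4-one | COc1cc(O)c2c(c1)O[C@H](c1ccc(OCc3ccccc3)c(Oc3ccc(B4OC(C)(C)C(C)(C)O4)cc3)c1)CC2=O | intermediate
20 | (4-{2-(benzyloxy)-5-[(S)-5-hydroxy-7-methoxy-4-oxochroman-2-yl]phenoxy}phenyl)boronic acid | COc1cc(O)c2c(c1)O[C@H](c1ccc(OCc3ccccc3)c(Oc3ccc(B(O)O)cc3)c1)CC2=O | intermediate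
21 | 2',4',6'-trihydroxyacetophenone | CC(=O)c1c(O)cc(O)cc1O | starting material
22 | 1-[2,4-bis(benzyloxy)-6-hydroxyphenyl]ethan-1-one | CC(=O)c1c(O)cc(OCc2ccccc2)cc1OCc1ccccc1 | intermediate
23 | (E)-1-[2,4-bis(benzyloxy)-6-hydroxyphenyl]-3-(dimethylamino)prop-2-en-1-one | CN(C)/C=C/C(=O)c1c(O)cc(OCc2ccccc2)cc1OCc1ccccc1 | intermediate
24 | 5,7-bis(benzyloxy)-4H-chromen-4-one | O=c1ccoc2cc(OCc3ccccc3)cc(OCc3ccccc3)c12 | intermediate
25 | (S)-2-{4-(benzyloxy)-3-[4-((S)-5,7-bis(benzyloxy)-4-oxochroman-2-yl)phenoxy]phenyl}-5-hydroxy-7-methoxychroman-4-one | COc1cc(O)c2c(c1)O[C@H](c1ccc(OCc3ccccc3)c(Oc3ccc([C@@H]4CC(=O)c5c(OCc6ccccc6)cc(OCc6ccccc6)cc5O4)cc3)c1)CC2=O | intermediate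
26 | 7-O-methyltetrahydroochnaflavone | COc1cc(O)c2c(c1)O[C@H](c1ccc(O)c(Oc3ccc([C@@H]4CC(=O)c5c(O)cc(O)cc5O4)cc3)c1)CC2=O | target

## Step count and risks

Total step count: 13. Longest linear sequence: 9 steps (steps 1, 3, 4, 5, 7, 8, 9, 12, 13).

**Step 7 (key step).** The most likely failure is competing excitation of the cross-conjugated enone, leading to photocycloaddition with the alkyne or photodecomposition. Slow capture of the acyl-substituted vinylketene, with dimerisation as the result, is the second risk. Either would drain material before the cyclobutenone forms. The fallback gives up the benzannulation and buys ring A. It sets out from aldehyde 3. Claisen–Schmidt condensation with commercial 2',6'-dihydroxy-4'-methoxyacetophenone (KOH, EtOH) should give (E)-3-[4-(benzyloxy)-3-(4-bromophenoxy)phenyl]-1-(2,6-dihydroxy-4-methoxyphenyl)prop-2-en-1-one F1. Cyclisation (NaOAc, EtOH, reflux) should then give the racemic flavanone, that is 18 together with (R)-2-[4-(benzyloxy)-3-(4-bromophenoxy)phenyl]-5-hydroxy-7-methoxychroman-4-one F2. Separation on a chiral stationary phase returns the route to 18.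

**Step 3.** The ester group lowers the nucleophilicity of the diene terminus, so conversion may be low and facial discrimination with this electron-rich aldehyde may be modest. Acid-induced elimination at the para-oxygenated benzylic carbon during the cyclocondensation is a further risk. The fallback builds the same ester stepwise from aldehyde 3.
- Asymmetric methallylboration with the Si-face-selective antipode of B-methallyldiisopinocampheylborane should give (S)-1-[4-(benzyloxy)-3-(4-bromophenoxy)phenyl]-3-methylbut-3-en-1-ol F3.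
- Silylation (Et3SiCl, imidazole) should give {(S)-1-[4-(benzyloxy)-3-(4-bromophenoxy)phenyl]-3-methylbut-3-en-1-yl}oxy(triethyl)silane F4.
- Ozonolysis (O3, CH2Cl2–MeOH, −78 °C; Me2S) should give (S)-4-[4-(benzyloxy)-3-(4-bromophenoxy)phenyl]-4-(triethylsilyloxy)butan-2-one F5.
- Claisen condensation of its kinetic lithium enolate (LiHMDS, THF, −78 °C) with dimethyl oxalate should give methyl (S)-6-[4-(benzyloxy)-3-(4-bromophenoxy)phenyl]-2,4-dioxo-6-(triethylsilyloxy)hexanoate F6.
- CF3CO2H in CH2Cl2 at 0 °C should remove the silyl group and cyclodehydrate F6, rejoining the route at 7.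

**Step 8.** Acetate at 80 °C may open ring C reversibly through the C3 enolate and so erode the configuration at C2. The fallback installs boron before any stereocentre exists. It sets out from aldehyde 3.
- Miyaura borylation (B2pin2, PdCl2(dppf), KOAc, dioxane, 80 °C) should give 4-(benzyloxy)-3-[4-(4,4,5,5-tetramethyl-1,3,2-dioxaborolan-2-yl)phenoxy]benzaldehyde F7.
- The conditions of step 3 with diene 5 should give methyl (S)-2-{4-(benzyloxy)-3-[4-(4,4,5,5-tetramethyl-1,3,2-dioxaborolan-2-yl)phenoxy]phenyl}-4-oxo-3,4-dihydro-2H-pyran-6-carboxylate F8.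
- Me3SnOH should give (S)-2-{4-(benzyloxy)-3-[4-(4,4,5,5-tetramethyl-1,3,2-dioxaborolan-2-yl)phenoxy]phenyl}-4-oxo-3,4-dihydro-2H-pyran-6-carboxylic acid F9.
- Oxalyl chloride and then diazomethane should give (S)-2-{4-(benzyloxy)-3-[4-(4,4,5,5-tetramethyl-1,3,2-dioxaborolan-2-yl)phenoxy]phenyl}-6-(2-diazoacetyl)-2,3-dihydro-4H-pyran-4-one F10.
- Benzannulation of F10 with 13 under the conditions of step 7 comes back to the route at 19.

**Step 12.** The 5-hydroxy-4-keto chelate of 20 may sequester the cationic palladium catalyst, and the electron-rich boronic acid may protodeboronate, so the addition to the electron-rich chromone could stall. The fallback moves the union to the aldehyde stage and lets the benzannulation come last. It sets out from aldehyde 3.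
- Borylation with B2(OH)4 (Pd(OAc)2, XPhos, KOAc, EtOH, 80 °C) should give {4-[2-(benzyloxy)-5-formylphenoxy]phenyl}boronic acid F11.
- Conjugate addition to chromone 24 under the conditions of step 12 should give 4-(benzyloxy)-3-{4-[(S)-5,7-bis(benzyloxy)-4-oxochroman-2-yl]phenoxy}benzaldehyde F12.
- The conditions of step 3 with diene 5 should give methyl (S)-2-[4-(benzyloxy)-3-{4-[(S)-5,7-bis(benzyloxy)-4-oxochroman-2-yl]phenoxy}phenyl]-4-oxo-3,4-dihydro-2H-pyran-6-carboxylate F13.
- Me3SnOH should give (S)-2-[4-(benzyloxy)-3-{4-[(S)-5,7-bis(benzyloxy)-4-oxochroman-2-yl]phenoxy}phenyl]-4-oxo-3,4-dihydro-2H-pyran-6-carboxylic acid F14.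
- Oxalyl chloride and then diazomethane should give (S)-2-[4-(benzyloxy)-3-{4-[(S)-5,7-bis(benzyloxy)-4-oxochroman-2-yl]phenoxy}phenyl]-6-(2-diazoacetyl)-2,3-dihydro-4H-pyran-4-one F15.
- Benzannulation of F15 with 13 under the conditions of step 7 rejoins the route at 25.

## Further compounds

F1 | step 7 | (E)-3-[4-(benzyloxy)-3-(4-bromophenoxy)phenyl]-1-(2,6-dihydroxy-4-methoxyphenyl)prop-2-en-1-one | COc1cc(O)c(C(=O)/C=C/c2ccc(OCc3ccccc3)c(Oc3ccc(Br)cc3)c2)c(O)c1
F2 | step 7 | (R)-2-[4-(benzyloxy)-3-(4-bromophenoxy)phenyl]-5-hydroxy-7-methoxychroman-4-one | COc1cc(O)c2c(c1)O[C@@H](c1ccc(OCc3ccccc3)c(Oc3ccc(Br)cc3)c1)CC2=O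
F3 | step 3 | (S)-1-[4-(benzyloxy)-3-(4-bromophenoxy)phenyl]-3-methylbut-3-en-1-ol | C=C(C)C[C@H](O)c1ccc(OCc2ccccc2)c(Oc2ccc(Br)cc2)c1
F4 | step 3 | {(S)-1-[4-(benzyloxy)-3-(4-bromophenoxy)phenyl]-3-methylbut-3-en-1-yl}oxy(triethyl)silane | C=C(C)C[C@H](O[Si](CC)(CC)CC)c1ccc(OCc2ccccc2)c(Oc2ccc(Br)cc2)c1
F5 | step 3 | (S)-4-[4-(benzyloxy)-3-(4-bromophenoxy)phenyl]-4-(triethylsilyloxy)butan-2-one | CC(=O)C[C@H](O[Si](CC)(CC)CC)c1ccc(OCc2ccccc2)c(Oc2ccc(Br)cc2)c1
F6 | step 3 | methyl (S)-6-[4-(benzyloxy)-3-(4-bromophenoxy)phenyl]-2,4-dioxo-6-(triethylsilyloxy)hexanoate | COC(=O)C(=O)CC(=O)C[C@H](O[Si](CC)(CC)CC)c1ccc(OCc2ccccc2)c(Oc2ccc(Br)cc2)c1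
F7 | step 8 | 4-(benzyloxy)-3-[4-(4,4,5,5-tetramethyl-1,3,2-dioxaborolan-2-yl)phenoxy]benzaldehyde | O=Cc1ccc(OCc2ccccc2)c(Oc2ccc(B3OC(C)(C)C(C)(C)O3)cc2)c1
F8 | step 8 | methyl (S)-2-{4-(benzyloxy)-3-[4-(4,4,5,5-tetramethyl-1,3,2-dioxaborolan-2-yl)phenoxy]phenyl}-4-oxo-3,4-dihydro-2H-pyran-6-carboxylate | COC(=O)C1=CC(=O)C[C@@H](c2ccc(OCc3ccccc3)c(Oc3ccc(B4OC(C)(C)C(C)(C)O4)cc3)c2)O1
F9 | step 8 | (S)-2-{4-(benzyloxy)-3-[4-(4,4,5,5-tetramethyl-1,3,2-dioxaborolan-2-yl)phenoxy]phenyl}-4-oxo-3,4-dihydro-2H-pyran-6-carboxylic acid | OC(=O)C1=CC(=O)C[C@@H](c2ccc(OCc3ccccc3)c(Oc3ccc(B4OC(C)(C)C(C)(C)O4)cc3)c2)O1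
F10 | step 8 | (S)-2-{4-(benzyloxy)-3-[4-(4,4,5,5-tetramethyl-1,3,2-dioxaborolan-2-yl)phenoxy]phenyl}-6-(2-diazoacetyl)-2,3-dihydro-4H-pyran-4-one | [N-]=[N+]=CC(=O)C1=CC(=O)C[C@@H](c2ccc(OCc3ccccc3)c(Oc3ccc(B4OC(C)(C)C(C)(C)O4)cc3)c2)O1
F11 | step 12 | {4-[2-(benzyloxy)-5-formylphenoxy]phenyl}boronic acid | O=Cc1ccc(OCc2ccccc2)c(Oc2ccc(B(O)O)cc2)c1
F12 | step 12 | 4-(benzyloxy)-3-{4-[(S)-5,7-bis(benzyloxy)-4-oxochroman-2-yl]phenoxy}benzaldehyde | O=Cc1ccc(OCc2ccccc2)c(Oc2ccc([C@@H]3CC(=O)c4c(OCc5ccccc5)cc(OCc5ccccc5)cc4O3)cc2)c1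
F13 | step 12 | methyl (S)-2-[4-(benzyloxy)-3-{4-[(S)-5,7-bis(benzyloxy)-4-oxochroman-2-yl]phenoxy}phenyl]-4-oxo-3,4-dihydro-2H-pyran-6-carboxylate | COC(=O)C1=CC(=O)C[C@@H](c2ccc(OCc3ccccc3)c(Oc3ccc([C@@H]4CC(=O)c5c(OCc6ccccc6)cc(OCc6ccccc6)cc5O4)cc3)c2)O1
F14 | step 12 | (S)-2-[4-(benzyloxy)-3-{4-[(S)-5,7-bis(benzyloxy)-4-oxochroman-2-yl]phenoxy}phenyl]-4-oxo-3,4-dihydro-2H-pyran-6-carboxylic acid | OC(=O)C1=CC(=O)C[C@@H](c2ccc(OCc3ccccc3)c(Oc3ccc([C@@H]4CC(=O)c5c(OCc6ccccc6)cc(OCc6ccccc6)cc5O4)cc3)c2)O1
F15 | step 12 | (S)-2-[4-(benzyloxy)-3-{4-[(S)-5,7-bis(benzyloxy)-4-oxochroman-2-yl]phenoxy}phenyl]-6-(2-diazoacetyl)-2,3-dihydro-4H-pyran-4-one | [N-]=[N+]=CC(=O)C1=CC(=O)C[C@@H](c2ccc(OCc3ccccc3)c(Oc3ccc([C@@H]4CC(=O)c5c(OCc6ccccc6)cc(OCc6ccccc6)cc5O4)cc3)c2)O1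
A1 | alternative 1 | (S)-1-[2-(benzyloxy)-6-fluoro-4-methoxyphenyl]-3-{4-(benzyloxy)-3-[4-((S)-3-[2,4-bis(benzyloxy)-6-fluorophenyl]-1-hydroxy-3-oxopropyl)phenoxy]phenyl}-3-hydroxypropan-1-one | COc1cc(F)c(C(=O)C[C@H](O)c2ccc(OCc3ccccc3)c(Oc3ccc([C@@H](O)CC(=O)c4c(F)cc(OCc5ccccc5)cc4OCc4ccccc4)cc3)c2)c(OCc2ccccc2)c1
A2 | alternative 1 | tetra-O-benzyl-7-O-methyltetrahydroochnaflavone | COc1cc(OCc2ccccc2)c2c(c1)O[C@H](c1ccc(OCc3ccccc3)c(Oc3ccc([C@@H]4CC(=O)c5c(OCc6ccccc6)cc(OCc6ccccc6)cc5O4)cc3)c1)CC2=O
A3 | alternative 2 | (S)-5,7-bis(benzyloxy)-2-ethynylchroman-4-one | C#C[C@@H]1CC(=O)c2c(OCc3ccccc3)cc(OCc3ccccc3)cc2O1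
A4 | alternative 2 | 2-[2-(benzyloxy)-5-chlorophenoxy]buta-1,3-diene | C=CC(=C)Oc1cc(Cl)ccc1OCc1ccccc1
A5 | alternative 2 | (S)-5,7-bis(benzyloxy)-2-{4-[2-(benzyloxy)-5-chlorophenoxy]phenyl}chroman-4-one | Clc1ccc(OCc2ccccc2)c(Oc2ccc([C@@H]3CC(=O)c4c(OCc5ccccc5)cc(OCc5ccccc5)cc4O3)cc2)c1
A6 | alternative 3 | (S)-3-[4-(benzyloxy)-3-(4-bromophenoxy)phenyl]-3-hydroxy-N-methoxy-N-methylpropanamide | CON(C)C(=O)C[C@H](O)c1ccc(OCc2ccccc2)c(Oc2ccc(Br)cc2)c1
A7 | alternative 3 | 3-(benzyloxy)-5-methoxy-2-(trimethylsilyl)phenyl trifluoromethanesulfonate | COc1cc(OCc2ccccc2)c([Si](C)(C)C)c(OS(=O)(=O)C(F)(F)F)c1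
A8 | alternative 3 | (S)-5-(benzyloxy)-2-[4-(benzyloxy)-3-(4-bromophenoxy)phenyl]-7-methoxychroman-4-one | COc1cc(OCc2ccccc2)c2c(c1)O[C@H](c1ccc(OCc3ccccc3)c(Oc3ccc(Br)cc3)c1)CC2=O
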